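Beside the four set-ups stands a neighbour of red charged with 4.4 × 10⁻⁴ M of precatalyst, and I want a rule that carries over to it.

| flask | substrate | reagent | precatalyst | time | remark |
|---|---|---|---|---|---|
| blue | 0.25 M (fed, over 30.0 min) | 0.200 M | 1.1 mM | 30 min | a stirred flask in which substrate is dosed at a steady rate over 30.0 min without added volume, worked up at 30 min |
| amber | 0.25 M | 0.200 M | 1.1 mM |  | one stirred flow tank at steady state, fed with the mixture as stated, mean residence time 30 min |
| ochre | 0.25 M | 0.200 M (fed, over 30.0 min) | 1.1 mM | 30 min | a stirred flask in which reagent is dosed at a steady rate over 30.0 min without added volume, worked up at 30 min |
| red | 0.25 M | 0.200 M | 1.1 mM | 30 min | everything together in a closed stirred flask, run for 30 min |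

* the set-up with the highest amount of target at the outlet or at the end, in percent of the substrate put in ("none" if the first two lie within 2 percentage points) (blue / amber / ochre / red / none)
* amount of target at the outlet or at the end, in percent of the substrate put in, blue
* amount of target at the outlet or at the end, in percent of the substrate put in, amber
* amount of target at the outlet or at the end, in percent of the substrate put in, ochre
* amount of target at the outlet or at the end, in percent of the substrate put in, red

- the stated concentrations are those of everything mixed, before any reaction; amounts are the same in each set-up
- the feed brings no volume worth counting
- run time (blue): 30 min

    substrate + free catalyst ⇌ catalyst intermediate A (K1 = 6.60 /M, k1 = 13.5 /M/s)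
    catalyst intermediate A → catalyst intermediate B (k2 = 0.638 /s)
    reagent + catalyst intermediate B ⇌ catalyst intermediate C (K3 = 7.6 /M, k3 = 2.53 /M/s)
    catalyst intermediate C → catalyst intermediate D (k4 = 0.521 /s)
    catalyst intermediate D → free catalyst + target (k5 = 0.748 /s)
    precatalyst ⇌ free catalyst (K6 = 0.790, k6 = 0.00122 /s)
    target + free catalyst ⇌ isomer of the product + free catalyst, rate k7*[free catalyst]*[target] forward; the back reaction follows from the equilibrium constant (K7 = 2.6, k7 = 0.253 /M/s)

The fastest rung is the round of catalyst forms. Each form holds the catalyst for its own time: the one-way steps for the inverse of their constants, the two binding steps for a time that grows as c(substrate) or c(reagent) falls and is stretched by falling back before going on. At the charged concentrations, free catalyst waits 1.25 s and catalyst intermediate B waits 3.24 s, longer than any other form. The waits add up to 9.31 s. This sum is the cycle time: the seconds one catalyst molecule needs for one trip round at the concentrations present.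

The next rung is the precatalyst. By itself its step relaxes with a half-life of 4.18 min, but free catalyst is 13.4% of the round, so the way back is weak and release runs with a time constant of 11.7 min, far slower than the cycle. I therefore take the round as steady and reckon with what it leaves free: once balanced, 85.5% of the catalyst sits in the round.

The run is longer than that release, yet with the lag counted I reckon red as if that share had turned for 19.2 min. At the cycle time of the charge, that gives 46.6% target in red. I take this as an estimate on the high side: the sum holds for the charged concentrations, and the waits of free catalyst and catalyst intermediate B grow as those concentrations fall. I put red first: a dosed flask starts short of its dosed charge and a tank sits at outlet concentrations.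

The forecast names red, with blue 33.5%, amber 35.5%, ochre 31% and red 38%, on the grounds of “full substrate and reagent from the start”. Its red stands lower than my figure.

The simulation gives red first, with blue 31.5%, amber 35.5%, ochre 30.7% and red 38.7%, so the forecast stands and my figure is 7.9 percentage points high. The ochre figure of the forecast holds for the stated charge: at 0.886 mM or 1.34 mM of precatalyst the ochre answer has moved by 5 points.

In red, the precatalyst step went on feeding the round, with precatalyst at 38.4% of the catalyst after 15.0 min and 22.1% after 30.0 min, while catalyst intermediate B became the resting state at 37.5%. With the 60% of substrate and 51% of reagent left in red, the cycle time reads 13.3 s, longer than at the charge.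

In the neighbour of red, the cycle time and the release start as before, so my figure scales with the precatalyst charge to 18.6%. The neighbour gives 17.4%.

(The numbers were drawn at random within sensible limits, and the outcome is calculated.)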